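The numbers of this flask were set for the occasion; the flask was simulated.

A small charge, 1.00 mM of protic impurity, can cost at most 2.00 % of the starting material, so I set it aside and watch the partner. Its 0.0400 M stands below the 0.0490 M of starting material left after that, which makes it the limiting reagent.

in all of them: starting material 0.050 M; protic impurity 1.00 mM

| charge | partner | second substrate | time | remark |
|---|---|---|---|---|
| ochre | 0.0400 M | 0.0500 M | 5.0 h | everything together in a closed stirred flask, run for 5.0 h |
| red | 0.0400 M | 0.0500 M (fed, over 2.50 h) | 5.0 h | a stirred flask in which second substrate is dosed at a steady rate over 2.50 h without added volume, worked up at 5.0 h |
| amber | 0.0400 M | 0.0500 M |  | one stirred flow tank at steady state, fed with the mixture as stated, mean residence time 5.0 h |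
| green | 0.0400 M (fed, over 2.50 h) | 0.0500 M | 5.0 h | a stirred flask in which partner is dosed at a steady rate over 2.50 h without added volume, worked up at 5.0 h |

    second substrate + partner → second product (k1 = 3.3 M⁻¹ h⁻¹)
    starting material + partner → target (k2 = 13 M⁻¹ h⁻¹)
    partner → decomposed reagent (k3 = 0.15 h⁻¹)
    starting material + protic impurity → quenched substrate (k4 = 430 M⁻¹ h⁻¹)

1. the set-up with the highest amount of target at the outlet or at the end, in percent of the starting material put in ("none" if the first two lie within 2 percentage points) (ochre / red / amber / green / none)
2. amount of target at the outlet or at the end, in percent of the starting material put in, ochre
3. amount of target at the outlet or at the end, in percent of the starting material put in, red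
4. amount of target at the outlet or at the end, in percent of the starting material put in, amber
5. amount of target at the outlet or at the end, in percent of the starting material put in, green

- the stated concentrations are those of everything mixed, before any reaction; amounts are the same in each set-up
- the feed brings no volume worth counting
- run time (ochre): 5.0 h

I follow one molecule of partner. It has three exits, to target, second product and decomposed reagent, and each exit pulls with a rate constant times what the partner meets, or with the bare constant for decomposition. So [partner] cancels from the odds. At the charge the pulls are 0.650 h⁻¹, 0.165 h⁻¹ and 0.15 h⁻¹, and the target's pull over their sum is 67.4 %, the fork share: the chance that this molecule becomes target.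

Counting every partner molecule as taking a fork, ochre starts from 53.9 % of the starting material put in. But the share sinks as starting material goes. That first figure leaves ochre 0.0221 M of starting material at the end, where the share, with second substrate held at its charge, is 47.7 %, and averaging start and end gives 46.0 %.

The weak link is that end value, taken from a first figure I already distrust. Reforged from 46.0 %, [starting material] ends at 0.0260 M, the end share is 51.8 %, and ochre stands at 47.6 %.

Red opens with no second substrate, so its start share is 81.2 %, and with the same end share I get 53.2 %. The share holds no [partner], so I give green the ochre figure. Amber works at outlet composition, so I put it near ochre's end share, at about 41.4 %. I commit to red.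

The forecast also names red, with figures lower than mine : 47.1 % for ochre, 51.1 % for red, 36 % for amber and 45.5 % for green, on the ground that “Delaying the second substrate gives the starting material the early, partner-rich period to itself”.

The flasks give 47.1 % for ochre, 51.3 % for red, 36.0 % for amber and 45.0 % for green, so red leads. Ochre ends with 50.9 % of its charged starting material. Amber holds 62.1 % of its starting material and 0.00892 M of partner, and the tank balance then puts second substrate at 0.0436 M. Amber's fork share is therefore 57.9 %, lower than the 67.4 % at the charge. Applied to the 77.7 % of partner consumed, it gives 36.0 % of the starting material put in.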